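The γ-lactone is disconnected at its O–C4 bond, so the last ring-forming event is the oxidation of one C–H bond. C4 of the 1,2-dioxane is the only tertiary C–H and the only carbon γ to the C1 carboxyl. A carboxylate-bound manganese oxidant should therefore turn the C4–H bond directly into the lactone C4–O bond with retention, closing the five-membered ring in one operation. The substrate is a 3,4-trans-4,6-dimethyl-1,2-dioxane-3-acetic acid whose C4–H is cis to the acetic acid arm and whose phenol is masked as an acetate. It is assembled by peroxyketal formation, oxa-Michael ring closure, C6 allylation and cross-metathesis.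

Key step: step 11

Remark: locants follow the 1,2-dioxane ring (C3 bears the acetic acid arm with C2 and C1, then C4, C5, C6), on which the target is (3R,4R,6S); the acid is set free before the aryl acetate is introduced, so the two esters never have to be differentiated.

Step 1
Reactants: 1 (E)-pent-3-en-2-ol (racemic)
Product: 2 (S,E)-pent-3-en-2-ol
Conditions: immobilised Candida antarctica lipase B, vinyl acetate (0.6 equiv), pentane, rt, run just past half conversion; alcohol separated from the ester by chromatography
Reagents that add atoms: none
Why: Lipase-catalysed kinetic resolution by transesterification, in which the enzyme acylates the (R)-alcohol (propenyl as large group, methyl as medium group) much faster, so the unreacted (S)-alcohol should be recovered in high enantiomeric purity.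

Step 2
Reactants: 2 (S,E)-pent-3-en-2-ol; 3 2-methoxypropene
Product: 6 (S,E)-4-methylhept-5-en-2-one, via mixed ketal 4 (not isolated), via allyl isopropenyl ether 5 (not isolated)
Conditions: 3 (4 equiv), EtCO2H (cat.), xylene, sealed tube, 130 °C
Reagents that add atoms: none
Why: Saucy–Marbet (ketal) Claisen rearrangement, in which weak-acid exchange and loss of methanol give the allyl isopropenyl ether, whose chair transition state with the carbinol methyl equatorial transfers the C–O stereocentre suprafacially to the new C–C stereocentre (the future C4, S) and gives the E-alkene.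

Step 3
Reactants: 6 (S,E)-4-methylhept-5-en-2-one; 7 methyl acrylate
Product: 8 methyl (S,E)-4-methyl-6-oxohept-2-enoate
Conditions: 7 (5 equiv), Hoveyda–Grubbs II (5 mol %), CH2Cl2, 40 °C
Reagents that add atoms: none
Why: Olefin cross-metathesis with an electron-poor partner in excess, which releases propene, gives the E-enoate as the thermodynamic product and does not touch the stereocentre.

Step 4
Reactants: 8 methyl (S,E)-4-methyl-6-oxohept-2-enoate
Product: 9 methyl (4S,E)-6-hydroperoxy-6-methoxy-4-methylhept-2-enoate (both C6 epimers)
Conditions: H2O2·urea (5 equiv), Sc(OTf)3 (cat.), MeOH, rt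
Reagents that add atoms: hydrogen peroxide (as its urea adduct), OO; methanol, CO
Why: Lewis-acid-catalysed peroxyketalisation of a methyl ketone with hydrogen peroxide in methanol, a known entry to α-methoxy hydroperoxides; the enoate is inert without base, and the new C6 centre forms as a mixture that is erased in step 6.

Step 5
Reactants: 9 methyl (4S,E)-6-hydroperoxy-6-methoxy-4-methylhept-2-enoate
Product: 10 methyl 2-[(3R,4S)-6-methoxy-4,6-dimethyl-1,2-dioxan-3-yl]acetate (both C6 epimers)
Conditions: Et2NH (cat.), CF3CH2OH, rt
Reagents that add atoms: none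
Why: Intramolecular oxa-Michael addition (6-exo-trig) of the hydroperoxide under mild amine catalysis in a fluorinated alcohol, in which a chair-like closure with the C4 methyl and the enoate both equatorial should favour the 3,4-trans ring (C3 R, C4–H cis to the arm); any 3,4-cis isomer is removed by chromatography.

Step 6
Reactants: 10 methyl 2-[(3R,4S)-6-methoxy-4,6-dimethyl-1,2-dioxan-3-yl]acetate; 11 allyltrimethylsilane
Product: 12 methyl 2-[(3R,4S,6S)-6-allyl-4,6-dimethyl-1,2-dioxan-3-yl]acetate
Conditions: 11 (3 equiv), TiCl4 (1.5 equiv), CH2Cl2, −78 °C; then H2O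
Reagents that add atoms: none
Why: Hosomi–Sakurai allylation of the peroxycarbenium ion formed by ionising the peroxyketal, a known C–C bond formation of alkoxy-1,2-dioxanes; both C6 epimers of 10 give the same cation, and axial attack on the half-chair that keeps the C3 and C4 substituents pseudo-equatorial should place the allyl group cis to the C3 arm and trans to the C4 methyl (C6 S).

Step 7
Reactants: 12 methyl 2-[(3R,4S,6S)-6-allyl-4,6-dimethyl-1,2-dioxan-3-yl]acetate
Product: 13 2-[(3R,4S,6S)-6-allyl-4,6-dimethyl-1,2-dioxan-3-yl]acetic acid
Conditions: LiOH·H2O (2 equiv), THF/H2O, 0 °C → rt; then 1 M HCl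
Reagents that add atoms: lithium hydroxide, [Li+].[OH-]
Why: Saponification of the methyl ester at low temperature, which 1,2-dioxane-3-acetates normally tolerate; it is placed here so that hydroxide never meets the aryl acetate.

Step 8
Reactants: 14 9-bromonon-1-ene; 15 4-bromophenyl acetate
Product: 17 4-(non-8-en-1-yl)phenyl acetate, via non-8-enylzinc bromide 16 (not isolated)
Conditions: 14, Zn dust (1.5 equiv), I2 (cat.), DMA, 70 °C; then 15, Pd(OAc)2 (2 mol %), SPhos (4 mol %), THF, rt
Reagents that add atoms: none
Why: Negishi sp3–sp2 cross-coupling, in which zinc insertion into the primary bromide and palladium/biarylphosphine coupling with the aryl bromide tolerate the aryl ester and the remote terminal alkene.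

Step 9
Reactants: 13 2-[(3R,4S,6S)-6-allyl-4,6-dimethyl-1,2-dioxan-3-yl]acetic acid; 17 4-(non-8-en-1-yl)phenyl acetate
Product: 18 2-[(3R,4S,6S)-6-[10-(4-acetoxyphenyl)dec-2-en-1-yl]-4,6-dimethyl-1,2-dioxan-3-yl]acetic acid (E/Z mixture)
Conditions: 17 (3 equiv), Hoveyda–Grubbs II (5 mol %), CH2Cl2, 40 °C
Reagents that add atoms: none
Why: Cross-metathesis of two unhindered terminal alkenes with the simpler partner in excess; ruthenium alkylidenes tolerate dialkyl peroxides, free carboxylic acids and aryl esters, and the alkene geometry does not matter because the double bond is reduced next.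

Step 10
Reactants: 18 2-[(3R,4S,6S)-6-[10-(4-acetoxyphenyl)dec-2-en-1-yl]-4,6-dimethyl-1,2-dioxan-3-yl]acetic acid
Product: 19 2-[(3R,4S,6S)-6-[10-(4-acetoxyphenyl)decyl]-4,6-dimethyl-1,2-dioxan-3-yl]acetic acid
Conditions: KO2CN=NCO2K (excess, in portions), AcOH, CH2Cl2, 0 °C → rt
Reagents that add atoms: none
Why: Diimide reduction (concerted syn transfer of two hydrogens from HN=NH) saturates the alkene without cleaving the O–O bond, which catalytic hydrogenation would not spare, and the acidic, alcohol-free medium leaves the aryl acetate intact.

Step 11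
Reactants: 19 2-[(3R,4S,6S)-6-[10-(4-acetoxyphenyl)decyl]-4,6-dimethyl-1,2-dioxan-3-yl]acetic acid
Product: 20 plakortolide S acetate, the cis-fused γ-lactone of 2-[(3R,4R,6S)-6-[10-(4-acetoxyphenyl)decyl]-4-hydroxy-4,6-dimethyl-1,2-dioxan-3-yl]acetic acid
Conditions: [Mn(OTf)2(TIPS-pdp)] (2 mol %, ligand enantiomer matched to 19), 30 % aq. H2O2 (2 equiv, syringe pump), (CF3)2CHOH, 0 °C, no added carboxylic acid
Reagents that add atoms: none
Why: The carboxylate of 19 binds manganese cis to the high-valent Mn–oxo formed from H2O2, the oxo abstracts the γ-hydrogen at C4 through a seven-membered transition state, and the bound carboxylate oxygen rebounds onto the C4 radical. The closest known reaction is the carboxylate-directed manganese-catalysed γ-C(sp3)–H lactonisation of aliphatic acids with hydrogen peroxide, used here on an acid that also carries a dialkyl peroxide. The γ-lactone ring closes by C4–O bond formation, a five-membered (5-exo) closure from the carboxylate onto C4 that can only give the cis-fused bicycle. The quaternary C4 centre forms with retention because rebound is faster than inversion of the radical, so it is controlled by the C4–H bond of 19 lying cis to the C3 arm. The step needs site selectivity over C3–H, C5–H2, the chain methylenes and the benzylic CH2; this rests on C4–H being the only tertiary and the only γ C–H within reach of the bound carboxylate, on deactivation of the α-oxy C3–H by hydrogen bonding of the fluorinated alcohol, and on the acetate lowering the electron density of the arene. The dialkyl peroxide has no O–H for metal-assisted heterolysis and should survive, the open question being whether rebound outruns attack of the C4 radical on the neighbouring O–O bond.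

Step 12
Reactants: 20 plakortolide S acetate
Product: 21 plakortolide S, the cis-fused γ-lactone of 2-[(3R,4R,6S)-4-hydroxy-6-[10-(4-hydroxyphenyl)decyl]-4,6-dimethyl-1,2-dioxan-3-yl]acetic acid
Conditions: immobilised Candida antarctica lipase B, n-BuOH (5 equiv), t-BuOMe, 30 °C
Reagents that add atoms: none
Why: Lipase-catalysed alcoholysis of the phenolic acetate under neutral conditions, in which the hindered γ-lactone and the peroxide are not substrates and no base is present that could eliminate the peroxide β to the lactone carbonyl.

Compound list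
1 | (E)-pent-3-en-2-ol (racemic) | C/C=C/C(C)O | starting material
2 | (S,E)-pent-3-en-2-ol | C/C=C/[C@H](C)O | intermediate
3 | 2-methoxypropene | C=C(C)OC | starting material
4 | (S,E)-4-[(2-methoxypropan-2-yl)oxy]pent-2-ene | C/C=C/[C@H](C)OC(C)(C)OC | intermediate
5 | (S,E)-4-(prop-1-en-2-yloxy)pent-2-ene | C/C=C/[C@H](C)OC(C)=C | intermediate
6 | (S,E)-4-methylhept-5-en-2-one | C/C=C/[C@@H](C)CC(C)=O | intermediate
7 | methyl acrylate | C=CC(=O)OC | starting material
8 | methyl (S,E)-4-methyl-6-oxohept-2-enoate | COC(=O)/C=C/[C@@H](C)CC(C)=O | intermediate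
9 | methyl (4S,E)-6-hydroperoxy-6-methoxy-4-methylhept-2-enoate (both C6 epimers) | COC(=O)/C=C/[C@@H](C)CC(C)(OC)OO | intermediate
10 | methyl 2-[(3R,4S)-6-methoxy-4,6-dimethyl-1,2-dioxan-3-yl]acetate (both C6 epimers) | COC1(C)C[C@H](C)[C@@H](CC(=O)OC)OO1 | intermediate
11 | allyltrimethylsilane | C=CC[Si](C)(C)C | starting material
12 | methyl 2-[(3R,4S,6S)-6-allyl-4,6-dimethyl-1,2-dioxan-3-yl]acetate | C=CC[C@@]1(C)C[C@H](C)[C@@H](CC(=O)OC)OO1 | intermediate
13 | 2-[(3R,4S,6S)-6-allyl-4,6-dimethyl-1,2-dioxan-3-yl]acetic acid | C=CC[C@@]1(C)C[C@H](C)[C@@H](CC(=O)O)OO1 | intermediate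
14 | 9-bromonon-1-ene | C=CCCCCCCCBr | starting material
15 | 4-bromophenyl acetate | CC(=O)Oc1ccc(Br)cc1 | starting material
16 | non-8-en-1-ylzinc bromide | C=CCCCCCCC[Zn]Br | intermediate
17 | 4-(non-8-en-1-yl)phenyl acetate | C=CCCCCCCCc1ccc(OC(C)=O)cc1 | intermediate
18 | 2-[(3R,4S,6S)-6-[10-(4-acetoxyphenyl)dec-2-en-1-yl]-4,6-dimethyl-1,2-dioxan-3-yl]acetic acid (E/Z mixture) | CC(=O)Oc1ccc(CCCCCCCC=CC[C@@]2(C)C[C@H](C)[C@@H](CC(=O)O)OO2)cc1 | intermediate
19 | 2-[(3R,4S,6S)-6-[10-(4-acetoxyphenyl)decyl]-4,6-dimethyl-1,2-dioxan-3-yl]acetic acid | C[C@]1(CCCCCCCCCCc2ccc(OC(C)=O)cc2)C[C@H](C)[C@@H](CC(O)=O)OO1 | intermediate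
20 | plakortolide S acetate | C[C@]1(CCCCCCCCCCc2ccc(OC(C)=O)cc2)C[C@@]2(C)OC(=O)C[C@H]2OO1 | intermediate
21 | plakortolide S | C[C@]1(CCCCCCCCCCc2ccc(O)cc2)C[C@@]2(C)OC(=O)C[C@H]2OO1 | target

Total step count: 12. Longest linear sequence: 11 steps (steps 1–7 and 9–12); step 8 is the convergent branch.

Steps most likely to fail

Step 11. After hydrogen abstraction the C4 radical may attack the adjacent O–O bond (epoxide formation with ring cleavage) before rebound, or oxidation may drift to the chain methylenes, the benzylic position or the arene. The fallback replaces the directed metal-oxo pathway by an undirected, concerted oxygen insertion that involves no free radical. It sets out from 19: a pre-formed solution of methyl(trifluoromethyl)dioxirane in 1,1,1-trifluoroacetone/CH2Cl2 at −20 to 0 °C, a known reagent for tertiary C–H hydroxylation with retention, should give 2-[(3R,4R,6S)-6-[10-(4-acetoxyphenyl)decyl]-4-hydroxy-4,6-dimethyl-1,2-dioxan-3-yl]acetic acid F1. Its hydroxyl is cis to the acetic acid arm, so it lactonises with catalytic pyridinium p-toluenesulfonate in CH2Cl2 and the route is rejoined at 20.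

Step 6. Ionisation of the cyclic peroxyketal may be followed by attack on the wrong face of the ring cation or by Lewis-acid-induced heterolysis of the ring O–O bond. The fallback forms the C6–allyl bond before the ring exists and closes the ring afterwards, giving up selectivity at C6 for reliability. It sets out from 9: silylation of the hydroperoxide (TBSOTf, 2,6-lutidine, CH2Cl2, −78 °C) gives methyl (4S,E)-6-[(tert-butyldimethylsilyl)peroxy]-6-methoxy-4-methylhept-2-enoate F2. Ionisation of its methoxy group with TiCl4 in the presence of 11 (CH2Cl2, −78 °C) gives methyl (4S,E)-6-[(tert-butyldimethylsilyl)peroxy]-4,6-dimethylnona-2,8-dienoate F3 as both C6 epimers. HF·pyridine in THF frees methyl (4S,E)-6-hydroperoxy-4,6-dimethylnona-2,8-dienoate F4, which is closed by the same amine-catalysed oxa-Michael addition (Et2NH, CF3CH2OH). Chromatography separates the (6S) isomer, and the route is rejoined at 12.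

Step 3. The metathesis may stall because the alkene is internal and branched at the allylic carbon and because the ketone can chelate the ruthenium alkylidene, leaving unreacted ketone and acrylate dimer. The fallback cleaves the alkene and olefinates instead. It sets out from 6: ozonolysis (O3, CH2Cl2, −78 °C; then Me2S) gives (S)-2-methyl-4-oxopentanal F5, which is used at once to avoid epimerisation α to the aldehyde. A Wittig reaction with methyl (triphenylphosphoranylidene)acetate (CH2Cl2, 0 °C → rt) then gives the E-enoate, and the route is rejoined at 8.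

Further compounds
F1 | step 11 | 2-[(3R,4R,6S)-6-[10-(4-acetoxyphenyl)decyl]-4-hydroxy-4,6-dimethyl-1,2-dioxan-3-yl]acetic acid | C[C@]1(CCCCCCCCCCc2ccc(OC(C)=O)cc2)C[C@@](C)(O)[C@@H](CC(O)=O)OO1
F2 | step 6 | methyl (4S,E)-6-[(tert-butyldimethylsilyl)peroxy]-6-methoxy-4-methylhept-2-enoate (both C6 epimers) | COC(=O)/C=C/[C@@H](C)CC(C)(OC)OO[Si](C)(C)C(C)(C)C
F3 | step 6 | methyl (4S,E)-6-[(tert-butyldimethylsilyl)peroxy]-4,6-dimethylnona-2,8-dienoate (both C6 epimers) | COC(=O)/C=C/[C@@H](C)CC(C)(CC=C)OO[Si](C)(C)C(C)(C)C
F4 | step 6 | methyl (4S,E)-6-hydroperoxy-4,6-dimethylnona-2,8-dienoate (both C6 epimers) | COC(=O)/C=C/[C@@H](C)CC(C)(CC=C)OO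
F5 | step 3 | (S)-2-methyl-4-oxopentanal | O=C[C@@H](C)CC(C)=O
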